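The route rests on cutting ring A at the C1–C10 bond beside the angular methyl (labdane numbering). The key step is an iron-hydride hydrogen-atom-transfer radical reductive alkylation: H· adds to an exocyclic C10=C20 methylene on a monocyclic ring-B ketone, which turns C20 into the angular methyl and C10 into a tertiary radical that closes ring A onto the C1 tosylhydrazone carbon; sulfinate and N2 then leave, so C1 ends as a plain CH2. One operation sets the quaternary C10 and the trans A/B fusion under control of C5, while C9 epimers and hydrazone isomers converge. The precursor is a 2-alkyl-3-methylene-4-(tert-alkyl)cyclohexanone bearing both side chains.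

Key step: step 10

Remark: atoms are numbered as in labdane (ring A = C1–C5, C10; ring B = C5–C10; C20 = angular methyl, C17 = carbon on C8); the half-ester 9 and the Grignard solution 2 are assumed to be purchasable.

Step 1
Reactants: 1 3-methylbut-2-enal; 2 [2-(1,3-dioxolan-2-yl)ethyl]magnesium bromide
Product: 3 5-(1,3-dioxolan-2-yl)-3,3-dimethylpentanal
Conditions: CuBr·SMe2 (10 mol %), TMSCl, THF, −78 to −40 °C; then 1 M citric acid, 0 °C
Reagents that add atoms: none
Why: Copper-catalysed, TMSCl-accelerated conjugate addition of the Grignard reagent to the β,β-disubstituted enal builds quaternary C4 with its two methyls and the masked C1 aldehyde, and no stereocenter is formed.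

Step 2
Reactants: 3 5-(1,3-dioxolan-2-yl)-3,3-dimethylpentanal; 4 but-3-en-2-one
Product: 6 (4R)-4-[4-(1,3-dioxolan-2-yl)-2-methylbutan-2-yl]cyclohex-2-en-1-one, via keto-aldehyde 5 (not isolated)
Conditions: (S)-2-[diphenyl(trimethylsilyloxy)methyl]pyrrolidine (20 mol %), ethyl 3,4-dihydroxybenzoate (20 mol %), neat, 4 °C; then LiOH·H2O, i-PrOH, rt
Reagents that add atoms: none
Why: Enamine Michael addition to the vinyl ketone, in which the vinyl ketone approaches the unshielded face of the (E)-enamine and so sets C5 (2S in 5, 4R in 6), followed by intramolecular aldol condensation (organocatalytic Robinson-type annulation).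

Step 3
Reactants: 6 (4R)-4-[4-(1,3-dioxolan-2-yl)-2-methylbutan-2-yl]cyclohex-2-en-1-one
Product: 7 {[(3S,4R)-4-[4-(1,3-dioxolan-2-yl)-2-methylbutan-2-yl]-3-methylcyclohex-1-en-1-yl]oxy}trimethylsilane
Conditions: Me2CuLi, TMSCl, THF, −78 °C
Reagents that add atoms: lithium dimethylcuprate [Li+].C[Cu-]C; chlorotrimethylsilane C[Si](C)(C)Cl
Why: Cuprate conjugate addition anti to the bulky C5 substituent with in situ O-silylation gives the regiodefined enol silane, and the new C10 center is only temporary.

Step 4
Reactants: 7 the (3S,4R)-enol silane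
Product: 8 (4S)-4-[4-(1,3-dioxolan-2-yl)-2-methylbutan-2-yl]-3-methylcyclohex-2-en-1-one
Conditions: Pd(OAc)2 (1.05 equiv), MeCN, rt
Reagents that add atoms: none
Why: Saegusa–Ito oxidation, in which the palladium enolate loses the C10–H by β-hydride elimination and returns the enone now carrying the future angular methyl, leaves C5 untouched.

Step 5
Reactants: 9 (3R)-5-methoxy-3-methyl-5-oxopentanoic acid (methyl hydrogen (R)-3-methylglutarate)
Product: 10 (4S)-4-methyloxan-2-one
Conditions: LiBH4 (2 equiv), THF, 0 °C to rt; then 2 M HCl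
Reagents that add atoms: none
Why: Chemoselective hydride reduction of the ester beside the lithium carboxylate and acid-promoted lactonization leave the stereocenter untouched (only its descriptor changes).

Step 6
Reactants: 10 (4S)-4-methyloxan-2-one
Product: 11 methyl (3R)-5-iodo-3-methylpentanoate
Conditions: TMSI, CH2Cl2, rt; then MeOH, rt
Reagents that add atoms: iodotrimethylsilane C[Si](C)(C)I; methanol CO
Why: Silyl-activated SN2 opening of the lactone by iodide at the primary O–CH2 carbon and in situ acid-catalysed esterification give the iodo ester with the remote stereocenter intact.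

Step 7
Reactants: 8 the (4S)-3-methyl enone; 11 methyl (3R)-5-iodo-3-methylpentanoate
Product: 12 methyl (3S)-5-{(3S)-3-[4-(1,3-dioxolan-2-yl)-2-methylbutan-2-yl]-2-methyl-6-oxocyclohex-1-en-1-yl}-3-methylpentanoate
Conditions: t-BuOK, t-BuOH/THF, 0 °C; then 11, 0 °C to rt
Reagents that add atoms: none
Why: Classical deconjugative α-alkylation of the thermodynamic exocyclic dienolate of a β-methyl cyclohexenone at C9, followed by return to conjugation, attaches the side chain, while C5 is not enolized because its C–H is hindered and poorly aligned with the π system.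

Step 8
Reactants: 12 the acetal enone
Product: 14 methyl (3S)-3-methyl-5-[(3S)-2-methyl-3-{2-methyl-5-[2-(4-methylbenzenesulfonyl)hydrazinylidene]pentan-2-yl}-6-oxocyclohex-1-en-1-yl]pentanoate, via aldehyde 13 (not isolated)
Conditions: TsNHNH2 (1.1 equiv), TsOH·H2O (10 mol %), THF/H2O, 40 °C
Reagents that add atoms: 4-methylbenzenesulfonohydrazide Cc1ccc(cc1)S(=O)(=O)NN
Why: Acid-catalysed acetal hydrolysis and condensation of the free aldehyde with the sulfonyl hydrazide occur chemoselectively because the hindered tetrasubstituted enone carbonyl does not condense.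

Step 9
Reactants: 14 the conjugated enone tosylhydrazone
Product: 15 methyl (3S)-3-methyl-5-[(3S)-2-methylidene-3-{2-methyl-5-[2-(4-methylbenzenesulfonyl)hydrazinylidene]pentan-2-yl}-6-oxocyclohexyl]pentanoate (mixture of C9 epimers)
Conditions: t-BuOK (3 equiv), t-BuOH/THF, 0 °C; then inverse quench into AcOH/THF/H2O, −78 °C
Reagents that add atoms: none
Why: Enone deconjugation by kinetic α-protonation at C9 of the exocyclic potassium dienolate moves the double bond to C10=C20 and makes C9 an epimerizable sp3 center.

Step 10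
Reactants: 15 the 3-methylidene ketone tosylhydrazone
Product: 17 methyl (3S)-3-methyl-5-[(1R,4aS,8aS)-5,5,8a-trimethyl-2-oxodecahydronaphthalen-1-yl]pentanoate, via N-tosylhydrazide 16 (not isolated)
Conditions: Fe(acac)3 (30 mol %), PhSiH3 (2.5 equiv), EtOH, 60 °C; then Et3N, 80 °C
Reagents that add atoms: none
Why: Fe(acac)3/PhSiH3/EtOH generates an iron hydride that transfers H· to the CH2 terminus of the only alkene (Markovnikov), so C20 becomes the methyl and C10 a tertiary radical; this radical adds to the C1 carbon of the tosylhydrazone, the hydrazinyl radical is reduced to the N-tosylhydrazide 16, and Et3N with heat expels sulfinate and then N2 to leave C1 as CH2. The closest known reaction type is the iron-hydride HAT radical reductive alkylation of unactivated alkenes with sulfonylhydrazones (the hydromethylation logic), together with 6-exo radical cyclizations onto hydrazones. Ring A closes in the 6-exo-trig mode onto C=N through a chair-like transition state with the tether equatorial on C5. The new stereocenter C10 is controlled by C5 and reinforced by C9: attack on the face anti to both flanking substituents puts C1 equatorial and the methyl axial (trans fusion), as in stepwise radical polyene cyclizations. C9, α to the ketone, is epimerized by Et3N to the equatorial side chain, so both C9 epimers and both hydrazone geometries converge on 17. The step needs ring closure to outrun reduction of the radical and HAT to occur before the alkene returns to conjugation, which the fast 6-exo addition to C=N and the neutral medium are expected to secure.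

Step 11
Reactants: 17 the trans-fused C8 ketone
Product: 18 methyl (3S)-3-methyl-5-[(1R,4aS,8aS)-5,5,8a-trimethyl-2-(trifluoromethanesulfonyloxy)-1,4,4a,5,6,7,8,8a-octahydronaphthalen-1-yl]pentanoate
Conditions: KN(SiMe3)2 (1.05 equiv), THF, −78 °C; then PhNTf2
Reagents that add atoms: N-phenylbis(trifluoromethanesulfonimide) O=S(=O)(N(c1ccccc1)S(=O)(=O)C(F)(F)F)C(F)(F)F
Why: Kinetic deprotonation at the unhindered C7 methylene (not at the hindered C9 methine) and O-sulfonylation fix the C7=C8 enol triflate without touching C9.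

Step 12
Reactants: 18 the enol triflate
Product: 19 dimethyl (5S,9R,10S,13S)-labd-7-ene-15,17-dioate (methyl (1R,4aS,8aS)-1-[(3S)-5-methoxy-3-methyl-5-oxopentyl]-5,5,8a-trimethyl-1,4,4a,5,6,7,8,8a-octahydronaphthalene-2-carboxylate)
Conditions: Pd(OAc)2 (5 mol %), PPh3, CO (1 atm), MeOH, Et3N, DMF, 60 °C
Reagents that add atoms: carbon monoxide [C-]#[O+]; methanol CO
Why: Palladium-catalysed methoxycarbonylation of the vinyl triflate (oxidative addition, CO insertion, methanolysis) installs C17 on the C7=C8 double bond.

Step 13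
Reactants: 19 the diester
Product: 20 (5S,9R,10S,13S)-labd-7-ene-15,17-diol
Conditions: i-Bu2AlH (6 equiv), CH2Cl2, −78 to 0 °C; Rochelle salt work-up
Reagents that add atoms: none
Why: Hydride reduction takes the conjugated ester (1,2-reduction) and the saturated ester to the two primary alcohols in one operation.

Step 14
Reactants: 20 the diol
Product: 21 (5S,9R,10S,13S)-labd-7-ene-15,17-diyl diacetate (target)
Conditions: Ac2O, pyridine, DMAP (cat.), CH2Cl2, rt
Reagents that add atoms: acetic anhydride CC(=O)OC(C)=O
Why: DMAP-catalysed acylation converts both primary alcohols into the acetates.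

Compound list
1 | 3-methylbut-2-enal | CC(C)=CC=O | starting material
2 | [2-(1,3-dioxolan-2-yl)ethyl]magnesium bromide | Br[Mg]CCC1OCCO1 | starting material
3 | 5-(1,3-dioxolan-2-yl)-3,3-dimethylpentanal | O=CCC(C)(C)CCC1OCCO1 | intermediate
4 | but-3-en-2-one | CC(=O)C=C | starting material
5 | (2S)-2-[4-(1,3-dioxolan-2-yl)-2-methylbutan-2-yl]-5-oxohexanal | O=C[C@@H](CCC(C)=O)C(C)(C)CCC1OCCO1 | intermediate (not isolated)
6 | (4R)-4-[4-(1,3-dioxolan-2-yl)-2-methylbutan-2-yl]cyclohex-2-en-1-one | O=C1C=C[C@H](C(C)(C)CCC2OCCO2)CC1 | intermediate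
7 | {[(3S,4R)-4-[4-(1,3-dioxolan-2-yl)-2-methylbutan-2-yl]-3-methylcyclohex-1-en-1-yl]oxy}trimethylsilane | C[Si](C)(C)OC1=C[C@@H](C)[C@H](C(C)(C)CCC2OCCO2)CC1 | intermediate
8 | (4S)-4-[4-(1,3-dioxolan-2-yl)-2-methylbutan-2-yl]-3-methylcyclohex-2-en-1-one | O=C1C=C(C)[C@H](C(C)(C)CCC2OCCO2)CC1 | intermediate
9 | (3R)-5-methoxy-3-methyl-5-oxopentanoic acid | OC(=O)C[C@@H](C)CC(=O)OC | starting material
10 | (4S)-4-methyloxan-2-one | O=C1C[C@@H](C)CCO1 | intermediate
11 | methyl (3R)-5-iodo-3-methylpentanoate | COC(=O)C[C@@H](C)CCI | intermediate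
12 | methyl (3S)-5-{(3S)-3-[4-(1,3-dioxolan-2-yl)-2-methylbutan-2-yl]-2-methyl-6-oxocyclohex-1-en-1-yl}-3-methylpentanoate | COC(=O)C[C@@H](C)CCC1=C(C)[C@H](C(C)(C)CCC2OCCO2)CCC1=O | intermediate
13 | methyl (3S)-3-methyl-5-[(3S)-2-methyl-3-(2-methyl-5-oxopentan-2-yl)-6-oxocyclohex-1-en-1-yl]pentanoate | COC(=O)C[C@@H](C)CCC1=C(C)[C@H](C(C)(C)CCC=O)CCC1=O | intermediate (not isolated)
14 | methyl (3S)-3-methyl-5-[(3S)-2-methyl-3-{2-methyl-5-[2-(4-methylbenzenesulfonyl)hydrazinylidene]pentan-2-yl}-6-oxocyclohex-1-en-1-yl]pentanoate | COC(=O)C[C@@H](C)CCC1=C(C)[C@H](C(C)(C)CCC=NNS(=O)(=O)c2ccc(C)cc2)CCC1=O | intermediate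
15 | methyl (3S)-3-methyl-5-[(3S)-2-methylidene-3-{2-methyl-5-[2-(4-methylbenzenesulfonyl)hydrazinylidene]pentan-2-yl}-6-oxocyclohexyl]pentanoate (C9 epimers) | COC(=O)C[C@@H](C)CCC1C(=O)CC[C@@H](C(C)(C)CCC=NNS(=O)(=O)c2ccc(C)cc2)C1=C | intermediate
16 | methyl (3S)-3-methyl-5-[(4aS,8aS)-5,5,8a-trimethyl-8-[2-(4-methylbenzenesulfonyl)hydrazinyl]-2-oxodecahydronaphthalen-1-yl]pentanoate (C1 and C9 unassigned) | COC(=O)C[C@@H](C)CCC1C(=O)CC[C@H]2C(C)(C)CCC(NNS(=O)(=O)c3ccc(C)cc3)[C@]12C | intermediate (not isolated)
17 | methyl (3S)-3-methyl-5-[(1R,4aS,8aS)-5,5,8a-trimethyl-2-oxodecahydronaphthalen-1-yl]pentanoate | COC(=O)C[C@@H](C)CC[C@H]1C(=O)CC[C@H]2C(C)(C)CCC[C@]12C | intermediate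
18 | methyl (3S)-3-methyl-5-[(1R,4aS,8aS)-5,5,8a-trimethyl-2-(trifluoromethanesulfonyloxy)-1,4,4a,5,6,7,8,8a-octahydronaphthalen-1-yl]pentanoate | COC(=O)C[C@@H](C)CC[C@H]1C(OS(=O)(=O)C(F)(F)F)=CC[C@H]2C(C)(C)CCC[C@]12C | intermediate
19 | dimethyl (5S,9R,10S,13S)-labd-7-ene-15,17-dioate | COC(=O)C[C@@H](C)CC[C@H]1C(C(=O)OC)=CC[C@H]2C(C)(C)CCC[C@]12C | intermediate
20 | (5S,9R,10S,13S)-labd-7-ene-15,17-diol | OCC[C@@H](C)CC[C@H]1C(CO)=CC[C@H]2C(C)(C)CCC[C@]12C | intermediate
21 | (5S,9R,10S,13S)-labd-7-ene-15,17-diyl diacetate | CC(=O)OCC[C@@H](C)CC[C@H]1C(COC(C)=O)=CC[C@H]2C(C)(C)CCC[C@]12C | target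

Total step count: 14. Longest linear sequence: 12 steps (steps 1–4 and 7–14); steps 5–6 make the side-chain iodide.

Steps most likely to fail

1. Step 10 (key step). The C10=C20 alkene may slip back into conjugation with the C8 ketone through enolization at C9 before hydrogen-atom transfer. The tertiary radical may also be reduced before it closes, or closure may occur on the other face of C10 and give the cis fusion. The fallback takes the carbonyl out of ring B for the ring closure. It sets out from 15: Luche reduction (NaBH4, CeCl3·7H2O, MeOH, −78 °C) should give the C8 carbinol F1 as a mixture at C8 and C9, which has no acidic C9–H and an all-sp3 chair ring B. The same Fe(acac)3/PhSiH3 closure and Et3N fragmentation should then give the bicyclic alcohol F2, whose ring-fusion isomers should be separable by chromatography. Dess–Martin oxidation and equilibration of C9 with DBU come back to the route at 17.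

2. Step 2. Enamine addition at the neopentyl-type α-carbon of 3 may be slow, and the configuration at C5 may erode by enolization during the basic condensation. The fallback builds the ring without asymmetric induction and sets C5 by enantioselective deprotonation. It sets out from 3 and 4: a pyrrolidine-enamine Robinson annulation should give the racemic enone F3, and H2 over Pd/C the achiral 4-substituted cyclohexanone F4. A chiral lithium amide (lithium bis[(S)-1-phenylethyl]amide or its enantiomer, TMSCl, LiCl, THF, −100 °C) should give the (4R)-enol silane F5. Saegusa–Ito oxidation with Pd(OAc)2 comes back to the route at 6.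

3. Step 7. The dienolate may be alkylated at oxygen, at C7 or twice, tert-butoxide may attack the ester of 11, or enolization toward C5 may erode its configuration. The fallback avoids dienolates through a three-component coupling. It sets out from 6: Me2CuLi followed by 11 with HMPA should give the 2,3-trans-3,4-trans ketone F6. TMSCl, NaI and Et3N in MeCN should give the more substituted enol silane F7, and Pd(OAc)2 comes back to the route at 12.

Further compounds
F1 | step 10 | methyl (3S)-5-[(3S)-6-hydroxy-2-methylidene-3-{2-methyl-5-[2-(4-methylbenzenesulfonyl)hydrazinylidene]pentan-2-yl}cyclohexyl]-3-methylpentanoate | COC(=O)C[C@@H](C)CCC1C(O)CC[C@@H](C(C)(C)CCC=NNS(=O)(=O)c2ccc(C)cc2)C1=C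
F2 | step 10 | methyl (3S)-5-[(4aS,8aS)-2-hydroxy-5,5,8a-trimethyldecahydronaphthalen-1-yl]-3-methylpentanoate | COC(=O)C[C@@H](C)CCC1C(O)CC[C@H]2C(C)(C)CCC[C@]12C
F3 | step 2 | rac-4-[4-(1,3-dioxolan-2-yl)-2-methylbutan-2-yl]cyclohex-2-en-1-one | O=C1C=CC(C(C)(C)CCC2OCCO2)CC1
F4 | step 2 | 4-[4-(1,3-dioxolan-2-yl)-2-methylbutan-2-yl]cyclohexan-1-one | O=C1CCC(C(C)(C)CCC2OCCO2)CC1
F5 | step 2 | {[(4R)-4-[4-(1,3-dioxolan-2-yl)-2-methylbutan-2-yl]cyclohex-1-en-1-yl]oxy}trimethylsilane | C[Si](C)(C)OC1=CC[C@H](C(C)(C)CCC2OCCO2)CC1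
F6 | step 7 | methyl (3S)-5-{(1R,2S,3R)-3-[4-(1,3-dioxolan-2-yl)-2-methylbutan-2-yl]-2-methyl-6-oxocyclohexyl}-3-methylpentanoate | COC(=O)C[C@@H](C)CC[C@H]1C(=O)CC[C@@H](C(C)(C)CCC2OCCO2)[C@@H]1C
F7 | step 7 | methyl (3S)-5-{(5R,6S)-5-[4-(1,3-dioxolan-2-yl)-2-methylbutan-2-yl]-6-methyl-2-[(trimethylsilyl)oxy]cyclohex-1-en-1-yl}-3-methylpentanoate | COC(=O)C[C@@H](C)CCC1=C(O[Si](C)(C)C)CC[C@@H](C(C)(C)CCC2OCCO2)[C@@H]1C
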